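The seven-membered ring, ring A, is C1 (acyloxy CH), C2 (CH2), C3 (C(OH)CH3), C4, C5, C6, C7 (CH-iPr). Ring B is C5, C8, C9, C10, C6. The plan hinges on taking C2 out. What remains of ring A is a 2-methyl-6-isopropylcyclohexanone, and its C1=C3 silyl enol ether is what a 2-silyloxydiene and cyclopent-2-enone give on cycloaddition. The key step exploits this C1=C3 bond: a single methylene transfer makes C1–C2 and C2–C3, linking all seven ring A carbons. FeCl3 afterwards severs C1–C3 to unveil a C2=C3 enone. The precursor is a cis-hydrindanone (C8 ketone) bearing a triethylsilyl enol ether; of its stereocentres only C6 persists.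

Key step: step 5

Convention: these atom numbers are used for every intermediate. α is the face of the bicycle that carries 6-H and β is the other face. In this numbering the target is 1R,3R,5S,6R,7S,8S,9R. That places 1-O, 3-OH, 7-isopropyl and the epoxide oxygen on α, and 5-H, 7-H, 3-CH3 and 9-CH3 on β.

Assumption: the (R)-configured oxazaborolidinium catalyst of step 4 is assigned by analogy with its sense of induction for acrylates and simple enones (diene on the Re face of the α-carbon, here C5). Should the antipode form, the (S)-catalyst is used.

Assumption: 3-benzyloxy-4-methoxybenzoic acid 24 is taken as a catalogue compound.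

Order of events: the ring B alkene is completed before ring A is functionalised. It is inert to the hydride and directed-oxidation steps that follow, so only the phenol needs a protecting group.

Step 1
Reactants: 1 3-methylbutanal; 2 isopropenylmagnesium bromide
Product: 3 (±)-2,5-dimethylhex-1-en-3-ol
Conditions: THF, 0 °C; aq NH4Cl
Reagents that add atoms: none
Why: Grignard 1,2-addition to an unhindered aldehyde; the carbinol centre is racemic and is erased in step 2.

Step 2
Reactants: 3 (±)-2,5-dimethylhex-1-en-3-ol
Product: 4 2,5-dimethylhex-1-en-3-one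
Conditions: Dess–Martin periodinane, CH2Cl2, 0 °C to rt
Reagents that add atoms: none
Why: Dess–Martin oxidation of a secondary allylic alcohol under neutral, non-aqueous conditions that spare the polymerisable 1,1-disubstituted enone; no stereocentre remains.

Step 3
Reactants: 4 2,5-dimethylhex-1-en-3-one
Product: 5 (3Z)-2,5-dimethyl-3-(triethylsilyloxy)hexa-1,3-diene
Conditions: Et3SiOTf, Et3N, CH2Cl2, 0 °C
Reagents that add atoms: triethylsilyl trifluoromethanesulfonate, CC[Si](CC)(CC)OS(=O)(=O)C(F)(F)F
Why: Soft enolisation (silyl triflate/amine) can only go toward the single CH2 group, and allylic 1,3-strain keeps the isopropyl group away from the isopropenyl group, so the Z enol ether forms and the isopropyl group sits on the outside of the s-cis diene.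

Step 4
Reactants: 5 (3Z)-2,5-dimethyl-3-(triethylsilyloxy)hexa-1,3-diene; 6 cyclopent-2-en-1-one
Product: 7 cis-hydrindanone triethylsilyl enol ether (C1=C3 enol ether; C8 ketone; 5-H 6-H 7-H all α; isopropyl β)
Conditions: (R)-1-(2-methylphenyl)-3,3-diphenyltetrahydro-1H,3H-pyrrolo[1,2-c][1,3,2]oxazaborole·HN(SO2CF3)2 (20 mol %), CH2Cl2, −78 to −20 °C
Reagents that add atoms: none
Why: Catalytic enantioselective Diels–Alder reaction in which the silyloxy group makes C7 the nucleophilic diene terminus so that it bonds to the enone β-carbon C6 (and C4 to C5), the endo approach of the outside-substituted diene places 5-H, 6-H and 7-H cis, and the boron-bound enone is shielded on one face so that C6 is set as in the target.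

Step 5
Reactants: 7 cis-hydrindanone triethylsilyl enol ether; 8 diiodomethane
Product: 9 siloxycyclopropane (1-triethylsilyloxy-3-methylbicyclo[4.1.0]heptane unit C1–C2–C3 fused to the cyclopentanone; C2 on the α face)
Conditions: Et2Zn, CH2I2 (1:1, excess), CH2Cl2, 0 °C to rt
Reagents that add atoms: diiodomethane (compound 8), ICI
Why: Et2Zn and CH2I2 exchange to an iodomethylzinc carbenoid that passes its methylene to the electron-rich C1=C3 bond through a concerted butterfly transition state, so C1–C2 and C2–C3 form in the same event; this is the Furukawa variant of the Simmons–Smith cyclopropanation, a standard reaction of silyl enol ethers. The only ring closed is the three-membered ring C1–C2–C3, formed by a [2+1] suprafacial addition rather than by cyclisation of a chain, and with it every carbon of ring A is connected. C1 and C3 become stereocentres whose cis relation is forced by the suprafacial addition and whose α orientation follows from the isopropyl group and the folded cyclopentanone covering the β face, but both return to sp2 in step 6, so this facial choice does not matter. The selectivities that do matter are secured by the substrate: the electrophilic carbenoid ignores the C8 ketone, no other C=C bond is present, and the site of insertion is dictated by the enol ether regiochemistry that the cycloaddition installed. Triethylsilyl is preferred to trimethylsilyl because it survives the acidic catalyst of step 4 and the Lewis acidic zinc iodides formed here, yet is small enough to admit the carbenoid to a tetrasubstituted alkene and labile enough for FeCl3.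

Step 6
Reactants: 9 siloxycyclopropane
Product: 11 cis-fused 3-methyl-7β-isopropylhydroazul-2-ene-1,8-dione (5-H 6-H 7-H all α), via β-chloro ketone 10 (not isolated)
Conditions: FeCl3, DMF, 0 °C to rt; then NaOAc, MeOH, reflux
Reagents that add atoms: none
Why: Oxidative ring expansion of a 1-siloxybicyclo[n.1.0]alkane: trivalent iron in FeCl3 takes one electron at the cyclopropanol oxygen, the shared C1–C3 bond breaks to give the C1 ketone and the tertiary C3 radical (favoured over the primary radical from C1–C2 cleavage), chlorine transfer gives 10, and acetate-induced E1cB loss of HCl gives the conjugated C2=C3 enone without touching C5, C6 or C7.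

Step 7
Reactants: 11 cis-fused enedione
Product: 12 trans-fused 3-methyl-7α-isopropylhydroazul-2-ene-1,8-dione (5β-H; 6α-H; 7β-H)
Conditions: NaOMe (0.3 equiv), MeOH, rt to 50 °C
Reagents that add atoms: none
Why: Base-mediated epimerisation under thermodynamic control: C5 (α to the C8 ketone) and C7 (α′ to the C1 ketone) equilibrate through their enolates against the fixed C6 toward the isomer in which the C5–C8, C6–C10 and C7–isopropyl bonds are all mutually trans and pseudo-equatorial on ring A.

Step 8
Reactants: 12 trans-fused enedione; 13 dimethyl(methylidene)ammonium iodide (Eschenmoser's salt)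
Product: 17 trans-fused 9-methylidene enedione, via C9 lithium enolate 14 (not isolated), via Mannich base 15 (not isolated), via methiodide 16 (not isolated)
Conditions: LiN(i-Pr)2 (1.05 equiv), THF, −78 °C; Me2N=CH2 I, −78 °C to rt; MeI, Et2O, rt; aq NaHCO3, CH2Cl2
Reagents that add atoms: dimethyl(methylidene)ammonium iodide (compound 13), C=[N+](C)C.[I-]
Why: Kinetic deprotonation removes a hydrogen from the unhindered C9 methylene of the cyclopentanone rather than the tertiary, isopropyl-shielded 7-H or the γ-hydrogens of the enone, and Mannich aminomethylation, quaternisation and E1cB elimination then give the exocyclic enone; the C9 centre of 15 and 16 is of no consequence.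

Step 9
Reactants: 17 trans-fused 9-methylidene enedione
Product: 19 C8 enol triflate with C8=C9 and 9-methyl, via 9-methyl lithium enolate 18 (not isolated)
Conditions: LiBH(s-Bu)3 (1.0 equiv), THF, −78 °C; N-(5-chloropyridin-2-yl)bis(trifluoromethanesulfonimide), −78 to 0 °C; H2O
Reagents that add atoms: N-(5-chloropyridin-2-yl)bis(trifluoromethanesulfonimide), FC(F)(F)S(=O)(=O)N(c1ccc(Cl)cn1)S(=O)(=O)C(F)(F)F
Why: Conjugate reduction with enolate trapping: the bulky borohydride adds hydride to the exposed terminal CH2 (which becomes the 9-methyl group) far faster than it attacks the hindered β,β-disubstituted C1 enone, and the regiodefined C8=C9 enolate is O-sulfonylated before it can equilibrate toward C5.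

Step 10
Reactants: 19 C8 enol triflate
Product: 20 trans-fused dienone (C1 ketone; C2=C3; C8=C9 with 9-methyl)
Conditions: Pd(OAc)2 (5 mol %), PPh3, HCO2H, Et3N, DMF, 60 °C
Reagents that add atoms: none
Why: Palladium-catalysed formate reduction of a vinyl triflate (oxidative addition to zerovalent palladium, formate exchange, decarboxylation, reductive elimination) replaces OTf by H with the double bond held at C8=C9, while the hindered enone is not reduced.

Step 11
Reactants: 20 trans-fused dienone
Product: 21 allylic alcohol (1α-OH cis to the 7α-isopropyl group)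
Conditions: LiBH(s-Bu)3 (1.5 equiv), THF, −78 to 0 °C; H2O
Reagents that add atoms: none
Why: 1,2-Reduction, the normal course for β,β-disubstituted cyclic enones with this reagent, in which the bulky hydride takes the equatorial-type path on the β face away from the α-isopropyl group and 6α-H (the sense that turns menthone into neomenthol), setting C1 with its oxygen α.

Step 12
Reactants: 21 allylic alcohol
Product: 22 2α,3α-epoxy-1α-alcohol
Conditions: VO(acac)2 (2 mol %), t-BuOOH, CH2Cl2, 0 °C to rt
Reagents that add atoms: tert-butyl hydroperoxide, CC(C)(C)OO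
Why: Hydroxyl-directed vanadium-catalysed epoxidation: the vanadate ester of the pseudo-axial 1α-OH delivers oxygen to the same face of C2=C3, which sets the C3–O bond α, and the isolated C8=C9 alkene, lacking an allylic hydroxyl, reacts far more slowly.

Step 13
Reactants: 22 2α,3α-epoxy-1α-alcohol
Product: 23 cis-1α,3α-diol (3β-methyl; C8=C9 intact)
Conditions: LiAlH4, THF, 0 °C to reflux; aqueous work-up
Reagents that add atoms: none
Why: SN2 hydride opening of the epoxide at the secondary C2 from the β face (the tertiary C3 is closed to hydride and a Payne shift is impossible for a cis epoxy alcohol) leaves the C3–O bond untouched, so the tertiary carbinol keeps its α configuration.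

Step 14
Reactants: 23 cis-1α,3α-diol; 24 3-benzyloxy-4-methoxybenzoic acid
Product: 26 C1 3-benzyloxy-4-methoxybenzoate of the diol, via mixed anhydride 25 (not isolated)
Conditions: 2,4,6-trichlorobenzoyl chloride, Et3N, toluene, rt; then 23, DMAP, rt to 60 °C
Reagents that add atoms: none
Why: Yamaguchi esterification in which DMAP attacks the less hindered carbonyl of the mixed anhydride and the acylpyridinium ion acylates the secondary C1 hydroxyl while the tertiary C3 hydroxyl stays free; the C1–O bond is not broken, so the configuration is kept.

Step 15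
Reactants: 26 C1 3-benzyloxy-4-methoxybenzoate
Product: 27 8α,9α-epoxide of 26
Conditions: mCPBA, CH2Cl2, 0 °C
Reagents that add atoms: 3-chloroperoxybenzoic acid, O=C(OO)c1cccc(Cl)c1
Why: Prilezhaev epoxidation of the only alkene, which should occur on the α face, anti to the two pseudo-axial allylic C–H bonds (5β-H and 10β-H) of the trans-fused cyclopentene envelope and on the side where the α C3 hydroxyl can hydrogen-bond to the peracid, setting C8 and C9 together.

Step 16
Reactants: 27 8α,9α-epoxide
Product: 28 CNP0106636.1
Conditions: H2 (1 atm), 10% Pd/C, EtOAc, rt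
Reagents that add atoms: none
Why: Hydrogenolysis of the aryl benzyl ether under neutral conditions, to which the non-benzylic trisubstituted epoxide, the ester and the tertiary alcohol are inert; no stereocentre is affected.

Compound list
1 | 3-methylbutanal | CC(C)CC=O | starting material
2 | isopropenylmagnesium bromide | C=C(C)[Mg]Br | starting material
3 | (±)-2,5-dimethylhex-1-en-3-ol | C=C(C)C(O)CC(C)C | intermediate
4 | 2,5-dimethylhex-1-en-3-one | C=C(C)C(=O)CC(C)C | intermediate
5 | (3Z)-2,5-dimethyl-3-(triethylsilyloxy)hexa-1,3-diene | C=C(C)/C(O[Si](CC)(CC)CC)=C/C(C)C | intermediate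
6 | cyclopent-2-en-1-one | O=C1C=CCC1 | starting material
7 | cis-hydrindanone triethylsilyl enol ether (4-isopropyl-6-methyl-5-triethylsilyloxy-2,3,3a,4,7,7a-hexahydroinden-1-one; 5-H, 6-H, 7-H α) | CC[Si](CC)(CC)OC1=C(C)C[C@H]2C(=O)CC[C@H]2[C@H]1C(C)C | intermediate
8 | diiodomethane | ICI | starting material
9 | siloxycyclopropane (C2 on the α face) | CC[Si](CC)(CC)O[C@@]12C[C@]1(C)C[C@H]3C(=O)CC[C@H]3[C@H]2C(C)C | intermediate
10 | β-chloro ketone (3-chloro-3-methyl, C3 epimers) | O=C1CC(C)(Cl)C[C@H]2C(=O)CC[C@H]2[C@H]1C(C)C | intermediate
11 | cis-fused enedione (7β-isopropyl) | O=C1C=C(C)C[C@H]2C(=O)CC[C@H]2[C@H]1C(C)C | intermediate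
12 | trans-fused enedione (5β-H, 6α-H, 7α-isopropyl) | O=C1C=C(C)C[C@@H]2C(=O)CC[C@H]2[C@@H]1C(C)C | intermediate
13 | dimethyl(methylidene)ammonium iodide | C=[N+](C)C.[I-] | starting material
14 | C9 lithium enolate of 12 | O=C1C=C(C)C[C@@H]2C(O[Li])=CC[C@H]2[C@@H]1C(C)C | intermediate
15 | Mannich base (9-dimethylaminomethyl, C9 epimers) | O=C1C=C(C)C[C@@H]2C(=O)C(CN(C)C)C[C@H]2[C@@H]1C(C)C | intermediate
16 | methiodide of 15 | O=C1C=C(C)C[C@@H]2C(=O)C(C[N+](C)(C)C)C[C@H]2[C@@H]1C(C)C.[I-] | intermediate
17 | trans-fused 9-methylidene enedione | O=C1C=C(C)C[C@@H]2C(=O)C(=C)C[C@H]2[C@@H]1C(C)C | intermediate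
18 | 9-methyl lithium enolate (C8=C9) | O=C1C=C(C)C[C@@H]2C(O[Li])=C(C)C[C@H]2[C@@H]1C(C)C | intermediate
19 | C8 enol triflate (C8=C9, 9-methyl) | O=C1C=C(C)C[C@@H]2C(OS(=O)(=O)C(F)(F)F)=C(C)C[C@H]2[C@@H]1C(C)C | intermediate
20 | trans-fused dienone | O=C1C=C(C)C[C@@H]2C=C(C)C[C@H]2[C@@H]1C(C)C | intermediate
21 | 1α-allylic alcohol | O[C@@H]1C=C(C)C[C@@H]2C=C(C)C[C@H]2[C@@H]1C(C)C | intermediate
22 | 2α,3α-epoxy-1α-alcohol | O[C@@H]1[C@@H]3O[C@]3(C)C[C@@H]2C=C(C)C[C@H]2[C@@H]1C(C)C | intermediate
23 | cis-1α,3α-diol | O[C@@H]1C[C@](C)(O)C[C@@H]2C=C(C)C[C@H]2[C@@H]1C(C)C | intermediate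
24 | 3-benzyloxy-4-methoxybenzoic acid | COc1ccc(C(=O)O)cc1OCc1ccccc1 | starting material
25 | mixed anhydride of 24 with 2,4,6-trichlorobenzoic acid | COc1ccc(C(=O)OC(=O)c2c(Cl)cc(Cl)cc2Cl)cc1OCc1ccccc1 | intermediate
26 | C1 3-benzyloxy-4-methoxybenzoate (C8=C9 alkene) | COc1ccc(C(=O)O[C@@H]2C[C@](C)(O)C[C@@H]3C=C(C)C[C@H]3[C@@H]2C(C)C)cc1OCc1ccccc1 | intermediate
27 | O-benzyl 8α,9α-epoxide | COc1ccc(C(=O)O[C@@H]2C[C@](C)(O)C[C@H]3[C@@H](C[C@@]4(C)O[C@@H]34)[C@@H]2C(C)C)cc1OCc1ccccc1 | intermediate
28 | CNP0106636.1 (1R,3R,5S,6R,7S,8S,9R in route numbering; C1 3-hydroxy-4-methoxybenzoate) | COc1ccc(C(=O)O[C@@H]2C[C@](C)(O)C[C@H]3[C@@H](C[C@@]4(C)O[C@@H]34)[C@@H]2C(C)C)cc1O | target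

Total step count: 16. Longest linear sequence: 16 steps (1 to 28).

Steps most likely to fail

**Step 4.**
- What may go wrong: sluggish cycloaddition of the hindered trisubstituted diene, protodesilylation of the diene by the acidic catalyst, or insufficient facial discrimination. Endo/exo leakage is harmless, since C5 and C7 are equilibrated in step 7.
- Fallback: auxiliary control in place of catalyst control, setting out from 5. The doubly activated dienophile (S)-2-(p-tolylsulfinyl)cyclopent-2-en-1-one F1 is held in its chelated conformation by ZnBr2 in CH2Cl2. It should take up the diene on the face away from the tolyl group and give the C5-sulfinyl Diels–Alder adduct F2.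
- Return to the route: reductive desulfinylation with SmI2 in THF/MeOH at −78 °C, then protonation of the resulting enolate at C5, comes back at 7.

**Step 11.**
- What may go wrong: competing conjugate reduction of the enone, or hydride delivery from the α face.
- Fallback: the oxygen at C3 is installed first and C1 is set on a saturated ketone, setting out from 20.
  - Weitz–Scheffer epoxidation (H2O2, NaOH, MeOH) should give the 2α,3α-epoxy ketone F3. The C8=C9 alkene is inert to the nucleophilic oxidant.
  - Reductive opening at C2 with the selenide–borate reagent from (PhSe)2 and NaBH4 in EtOH/AcOH gives the 3α-hydroxy ketone F4.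
- Return to the route: reduction of this menthone-like 2-isopropylcycloalkanone with LiBH(s-Bu)3 delivers hydride anti to the isopropyl group and comes back at 23.

**Step 15.**
- What may go wrong: poor facial selectivity of the peracid at C8=C9.
- Fallback: a halohydrin sequence that places oxygen on the face opposite to the one electrophiles prefer, setting out from 26. NBS in aqueous acetone at 0 °C forms the bromonium ion on the more accessible face. Water opens it anti at the tertiary C9 to give the 8β-bromo-9α-hydroxy compound F5.
- Return to the route: DBU in CH2Cl2 closes the 9α-oxygen onto C8 with inversion and comes back at 27.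

Further compounds
F1 | step 4 | (S)-2-(p-tolylsulfinyl)cyclopent-2-en-1-one | Cc1ccc(cc1)[S@](=O)C1=CCCC1=O
F2 | step 4 | C5-sulfinyl Diels–Alder adduct | CC[Si](CC)(CC)OC1=C(C)C[C@@]2([S@@](=O)c3ccc(C)cc3)C(=O)CC[C@H]2[C@H]1C(C)C
F3 | step 11 | 2α,3α-epoxy ketone | O=C1[C@@H]3O[C@]3(C)C[C@@H]2C=C(C)C[C@H]2[C@@H]1C(C)C
F4 | step 11 | 3α-hydroxy ketone | O=C1C[C@](C)(O)C[C@@H]2C=C(C)C[C@H]2[C@@H]1C(C)C
F5 | step 15 | 8β-bromo-9α-hydroxy compound | COc1ccc(C(=O)O[C@@H]2C[C@](C)(O)C[C@@H]3[C@@H](Br)[C@](C)(O)C[C@H]3[C@@H]2C(C)C)cc1OCc1ccccc1
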